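The retrosynthesis cuts the C6 and C1 esters, takes the oxirane back to a C4 acetyl group, and takes C6–O plus C7=CH2 back to a cyclic allylsilane (C7–CH2–SiMe2–O–C1). It then cuts C7a–C3a and C4–C5 (Diels–Alder), the diene (enyne metathesis), C3a=C4 (Wittig), C1–C2 (alkoxyallylboration) and C2–C3 (Fráter–Seebach).
In the forward direction the open chain C7a–C1–C2–C3–C3a is built first and a temporary oxasilacyclohexene is closed by ring-closing enyne metathesis. One intramolecular Diels–Alder reaction then closes the cyclopentane and, with it, the cyclohexane as the last carbocycle. The silicon ring is removed while it delivers C6–OH and the exocyclic methylene.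
The enabling feature is that the C1 oxygen and C7 are cis on the C1–C7a bond (O–C1–C7a–C7=CH2). One SiMe2 unit can therefore tie O1 and the methylene carbon into a six-membered ring that contains the C7=C7a half of the diene. The trans H-3a/H-4 pair next to a carbonyl-derived C4 substituent is the imprint of an E-enone.
Stereochemistry: C1' comes from ethyl (S)-3-hydroxybutanoate, C3 from chelate-controlled alkylation, and C1/C2 from reagent-controlled allylboration. C7a, C3a and C4 are set in the cycloaddition (tether, endo rule, E geometry). The oxirane carbon is set by Felkin–Anh addition, C6 by anti-SE2' epoxidation of the allylsilane, and the side-chain carbinol comes from (S)-lactic acid.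

Key step: step 15

Numbering: the octahydro-1H-indene numbering of the target is used for all intermediates. C1 and C2 are the isobutyrate carbons, C3 carries the 1-acetoxyethyl group (C1'), C3a and C7a are the ring fusion, C4 carries the oxirane, C6 carries the enoate, and C7 carries =CH2. β is the face of H-3a and α the face of H-7a.
Assumption: 3-(methoxymethoxy)prop-1-ene and (S)-2-acetoxypropanoyl chloride are taken as purchasable, and the oxirane is treated as a functional group added once the carbocyclic skeleton is complete.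

Step 1
Reactants: 1 ethyl (3S)-3-hydroxybutanoate
Product: 2 ethyl (2S,3S)-2-[(benzyloxy)methyl]-3-hydroxybutanoate
Conditions: LDA (2.2 equiv), THF, −78 to −20 °C; BnOCH2Cl, DMPU, −78 to −30 °C
Reagents that add atoms: benzyl chloromethyl ether, ClCOCc1ccccc1
Why: Fráter–Seebach alkylation: the lithium-chelated dianion of the β-hydroxy ester takes up the reactive chloromethyl ether on the face away from the C1' methyl group, which sets C3 anti to the C1' oxygen and brings in C2 as a masked CH2OH.

Step 2
Reactants: 2 ethyl (2S,3S)-2-[(benzyloxy)methyl]-3-hydroxybutanoate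
Product: 3 (2S,3S)-2-[(benzyloxy)methyl]butane-1,3-diol
Conditions: LiAlH4, THF, 0 °C
Reagents that add atoms: none
Why: Standard LiAlH4 ester reduction turns the future C3a into a CH2OH group without touching C3 or C1'.

Step 3
Reactants: 3 (2S,3S)-2-[(benzyloxy)methyl]butane-1,3-diol
Product: 4 (4S,5R)-5-[(benzyloxy)methyl]-2,2,4-trimethyl-1,3-dioxane (4,5-trans)
Conditions: Me2C(OMe)2, PPTS (cat.), CH2Cl2, rt
Reagents that add atoms: 2,2-dimethoxypropane, COC(C)(C)OC
Why: Acid-catalysed transacetalisation ties the only two free hydroxyls (on C3a and C1') into a 1,3-dioxane with methyl and CH2OBn trans-diequatorial, so one helper protects both oxygens.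

Step 4
Reactants: 4 (4S,5R)-5-[(benzyloxy)methyl]-2,2,4-trimethyl-1,3-dioxane
Product: 5 [(4S,5R)-2,2,4-trimethyl-1,3-dioxan-5-yl]methanol
Conditions: H2 (1 atm), Pd/C, EtOAc, rt
Reagents that add atoms: none
Why: Catalytic hydrogenolysis of the benzyl ether under neutral conditions leaves the acetonide intact and frees the C2 hydroxyl.

Step 5
Reactants: 5 [(4S,5R)-2,2,4-trimethyl-1,3-dioxan-5-yl]methanol
Product: 6 (4S,5R)-2,2,4-trimethyl-1,3-dioxane-5-carbaldehyde
Conditions: Dess–Martin periodinane, NaHCO3, CH2Cl2, 0 °C to rt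
Reagents that add atoms: none
Why: Buffered Dess–Martin oxidation gives the aldehyde without epimerisation, and C3 is in any case held in its more stable equatorial arrangement.

Step 6
Reactants: 6 (4S,5R)-2,2,4-trimethyl-1,3-dioxane-5-carbaldehyde
Product: 7 (1R,2R)-2-(methoxymethoxy)-1-[(4S,5S)-2,2,4-trimethyl-1,3-dioxan-5-yl]but-3-en-1-ol (C1/C2 syn)
Conditions: CH2=CHCH2OCH2OMe, s-BuLi, THF, −78 °C; (−)-Ipc2BOMe; BF3·OEt2; then 6, −78 °C; NaOH, H2O2
Reagents that add atoms: 3-(methoxymethoxy)prop-1-ene, C=CCOCOC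
Why: Brown (Z)-γ-alkoxyallylboration through a closed chair transition state: the Z geometry gives the C1/C2 syn pattern, the isopinocampheyl groups derived from (+)-α-pinene select the aldehyde face, and this is also the anti-Felkin sense that Z-allylboranes prefer with α-branched aldehydes.

Step 7
Reactants: 7 (1R,2R)-2-(methoxymethoxy)-1-[(4S,5S)-2,2,4-trimethyl-1,3-dioxan-5-yl]but-3-en-1-ol
Product: 8 (1R,2R)-2-(methoxymethoxy)-1-[(4S,5R)-2,2,4-trimethyl-1,3-dioxan-5-yl]but-3-en-1-yl 2-methylpropanoate
Conditions: (i-PrCO)2O, Et3N, DMAP, CH2Cl2, rt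
Reagents that add atoms: isobutyric anhydride, CC(C)C(=O)OC(=O)C(C)C
Why: DMAP-catalysed acylation puts the final C2 isobutyrate on the only free hydroxyl, where it also serves as the protecting group.

Step 8
Reactants: 8 (1R,2R)-2-(methoxymethoxy)-1-[(4S,5R)-2,2,4-trimethyl-1,3-dioxan-5-yl]but-3-en-1-yl 2-methylpropanoate
Product: 9 (3R,4R,5R,6S)-6-hydroxy-5-(hydroxymethyl)-3-(methoxymethoxy)hept-1-en-4-yl 2-methylpropanoate
Conditions: AcOH–H2O (4:1), rt
Reagents that add atoms: none
Why: Mild aqueous acid hydrolyses the 1,3-dioxane acetonide much faster than the methoxymethyl ether or the hindered ester.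

Step 9
Reactants: 9 (3R,4R,5R,6S)-6-hydroxy-5-(hydroxymethyl)-3-(methoxymethoxy)hept-1-en-4-yl 2-methylpropanoate
Product: 11 (3E,5R,6R,7R)-5-[(1S)-1-hydroxyethyl]-7-(methoxymethoxy)-2-oxonona-3,8-dien-6-yl 2-methylpropanoate, via β-hydroxy aldehyde 10 (not isolated)
Conditions: TEMPO (10 mol%), PhI(OAc)2, CH2Cl2, rt; then Ph3P=CHC(O)Me (excess), rt
Reagents that add atoms: 1-(triphenylphosphoranylidene)propan-2-one, CC(=O)C=P(c1ccccc1)(c1ccccc1)c1ccccc1
Why: Nitroxyl-catalysed oxidation takes only the primary alcohol and the aldehyde is trapped at once by Wittig olefination with a stabilised ylide, which gives the E-enone and leaves no time for epimerisation at C3 or retro-aldol loss.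

Step 10
Reactants: 11 (3E,5R,6R,7R)-5-[(1S)-1-hydroxyethyl]-7-(methoxymethoxy)-2-oxonona-3,8-dien-6-yl 2-methylpropanoate
Product: 12 (3E,5R,6R,7R)-5-[(1S)-1-acetoxyethyl]-7-(methoxymethoxy)-2-oxonona-3,8-dien-6-yl 2-methylpropanoate
Conditions: Ac2O, pyridine, DMAP (cat.), CH2Cl2, 0 °C
Reagents that add atoms: acetic anhydride, CC(=O)OC(C)=O
Why: Standard acetylation installs the final C1' acetate, and the weak base at 0 °C avoids vinylogous β-elimination from the γ-position of the enone.

Step 11
Reactants: 12 (3E,5R,6R,7R)-5-[(1S)-1-acetoxyethyl]-7-(methoxymethoxy)-2-oxonona-3,8-dien-6-yl 2-methylpropanoate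
Product: 13 (3E,5R,6R,7R)-5-[(1S)-1-acetoxyethyl]-7-hydroxy-2-oxonona-3,8-dien-6-yl 2-methylpropanoate
Conditions: Me2BBr, CH2Cl2, −78 °C; then aq. NaHCO3–THF
Reagents that add atoms: none
Why: Bromodimethylborane cleaves methoxymethyl ethers chemoselectively at −78 °C (Lewis-acid-assisted acetal cleavage with hydrolytic work-up) and leaves the esters, the enone and the allylic C–O bond alone.

Step 12
Reactants: 14 3-bromoprop-1-yne; 15 dichloro(dimethyl)silane
Product: 17 chloro(dimethyl)(prop-2-yn-1-yl)silane, via allenylmagnesium bromide 16 (not isolated)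
Conditions: Mg, HgCl2 (1 mol%), Et2O, 0 °C; then Me2SiCl2 (3 equiv), −78 °C to rt; distillation
Reagents that add atoms: none
Why: Grignard formation from propargyl bromide gives the allenyl metal, which attacks the chlorosilane through its γ-carbon (SE2') to give the propargylsilane, and the excess of Me2SiCl2 suppresses double substitution.

Step 13
Reactants: 13 (3E,5R,6R,7R)-5-[(1S)-1-acetoxyethyl]-7-hydroxy-2-oxonona-3,8-dien-6-yl 2-methylpropanoate; 17 chloro(dimethyl)(prop-2-yn-1-yl)silane
Product: 18 (3E,5R,6R,7R)-5-[(1S)-1-acetoxyethyl]-7-{[dimethyl(prop-2-yn-1-yl)silyl]oxy}-2-oxonona-3,8-dien-6-yl 2-methylpropanoate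
Conditions: imidazole, CH2Cl2, 0 °C
Reagents that add atoms: none
Why: Standard imidazole-mediated silylation of the one free (allylic, C1) hydroxyl attaches the alkyne through the silicon tether.

Step 14
Reactants: 18 (3E,5R,6R,7R)-5-[(1S)-1-acetoxyethyl]-7-{[dimethyl(prop-2-yn-1-yl)silyl]oxy}-2-oxonona-3,8-dien-6-yl 2-methylpropanoate
Product: 19 (1R,2R,3E)-2-[(1S)-1-acetoxyethyl]-1-[(6R)-4-ethenyl-2,2-dimethyl-3,6-dihydro-2H-1,2-oxasilin-6-yl]-5-oxohex-3-en-1-yl 2-methylpropanoate
Conditions: second-generation Grubbs catalyst (H2IMes)(PCy3)Cl2Ru=CHPh (5 mol%), ethylene (1 atm), CH2Cl2 (5 mM), rt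
Reagents that add atoms: none
Why: Ring-closing enyne metathesis of a silyl-ether-tethered 1,7-enyne in the exo mode closes the six-membered oxasilacycle and moves the CH2 of the C7a vinyl group onto C6, so that the C5=C6–C7=C7a diene with its CH2Si substituent on C7 arises in one atom-economical step with no new stereocentre.

Step 15
Reactants: 19 (1R,2R,3E)-2-[(1S)-1-acetoxyethyl]-1-[(6R)-4-ethenyl-2,2-dimethyl-3,6-dihydro-2H-1,2-oxasilin-6-yl]-5-oxohex-3-en-1-yl 2-methylpropanoate
Product: 20 siloxane-bridged cycloadduct: trans-fused 2,3,3a,4,5,7a-hexahydro-1H-indene (C6=C7) with 4β-acetyl; 3β-[(1S)-1-acetoxyethyl]; 2α-isobutyryloxy; an O–SiMe2–CH2 bridge from the 1β-oxygen to C7; H-3a β; H-7a α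
Conditions: Me2AlCl (2.5 equiv), CH2Cl2, −78 to −30 °C
Reagents that add atoms: none
Why: Me2AlCl binds the enone carbonyl and the 2-(silylmethyl)diene adds to it in a concerted but asynchronous suprafacial [4+2] process in which C7a–C3a runs ahead of C4–C5, because the C–Si bond makes C7a the most nucleophilic diene terminus and C3a is the β-carbon of the enone, so the regiochemistry imposed by the tether is also the electronically preferred "para" one. The closest known reaction type is the Lewis-acid-promoted type 1 intramolecular Diels–Alder reaction of (E,E)-nona-1,3,8-trienes with a terminal carbonyl group, which gives trans-hydrindenes, together with the Diels–Alder chemistry of 2-(trimethylsilylmethyl)buta-1,3-diene. Both carbocycles close in this one event in the fused mode: the cyclopentane (C1–C2–C3–C3a–C7a) through C7a–C3a across the three-atom tether, and the cyclohexene (C3a–C4–C5–C6–C7–C7a) through C7a–C3a plus C4–C5. C7a is fixed by C1, since O1 is locked into the oxasilacycle that contains C7=C7a and the dienophile can reach only the diene face on which C2 stands, which makes H-7a cis to H-1; C3a follows from the endo transition state (acetyl under the diene, tether exo), which gives the trans ring fusion; C4 follows from the E geometry, which puts the acetyl group trans to C3 and hence equatorial. The selectivity needed is endo over exo, and it is secured by carbonyl complexation at low temperature and by the fact that the endo array also places the bulky C3 side chain pseudo-equatorial on the forming five-membered ring. The esters bind the Lewis acid only reversibly, which is why more than two equivalents are used.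

Step 16
Reactants: 20 siloxane-bridged cycloadduct (4β-acetyl)
Product: 22 siloxane-bridged hydrindene with 4β-[(2R)-2-methyloxiran-2-yl] in place of the acetyl group, via lithium chlorohydrinate 21 (not isolated)
Conditions: ClCH2I, MeLi·LiBr, THF, −78 °C to rt
Reagents that add atoms: chloroiodomethane, ClCI
Why: Chloromethyllithium made in situ adds to the ketone far faster than to esters at −78 °C and the chlorohydrinate closes to the oxirane on warming (carbenoid epoxidation of a ketone); Felkin–Anh attack anti to the C4–C3a bond with C5H2 next to the carbonyl oxygen gives the (R) oxirane carbon.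

Step 17
Reactants: 22 siloxane-bridged hydrindene with 4β-[(2R)-2-methyloxiran-2-yl]
Product: 24 1β,6α-diol: trans-octahydro-1H-indene with 7-methylidene; 1β-OH; 6α-OH; 2α-isobutyryloxy; 3β-[(1S)-1-acetoxyethyl]; 4β-[(2R)-2-methyloxiran-2-yl], via epoxysilane 23 (not isolated)
Conditions: m-CPBA, NaHCO3, CH2Cl2, 0 °C; then Bu4NF–AcOH (1:1), THF, 0 °C
Reagents that add atoms: 3-chloroperoxybenzoic acid, O=C(OO)c1cccc(Cl)c1
Why: The allylsilane is epoxidised anti to its C–Si bond and away from the SiMe2 bridge on the β face (anti-SE2' sense), which places oxygen on the α face of C6, and fluoride then triggers a Peterson-type β-elimination that opens the C7–O bond, turns the silicon-bound CH2 into the exocyclic methylene and releases the C1 hydroxyl.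

Step 18
Reactants: 25 (2S)-2-acetoxypropanoyl chloride
Product: 26 (2S)-3-oxobutan-2-yl acetate
Conditions: MeMgBr (1.0 equiv), Fe(acac)3 (3 mol%), THF, −78 °C
Reagents that add atoms: methylmagnesium bromide, C[Mg]Br
Why: Iron-catalysed acylation of a Grignard reagent with an acid chloride stops at the ketone at −78 °C and touches neither the acetate nor the stereocentre taken from (S)-lactic acid.

Step 19
Reactants: 26 (2S)-3-oxobutan-2-yl acetate
Product: 27 tert-butyl (2E,4S)-4-acetoxy-3-methylpent-2-enoate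
Conditions: Ph3P=CHCO2t-Bu, toluene, 90 °C
Reagents that add atoms: tert-butyl (triphenylphosphoranylidene)acetate, CC(C)(C)OC(=O)C=P(c1ccccc1)(c1ccccc1)c1ccccc1
Why: Wittig olefination of the activated α-acyloxy ketone with a stabilised ylide under neutral conditions gives the E-alkene, with the ester trans to the branched C4, without racemisation.

Step 20
Reactants: 27 tert-butyl (2E,4S)-4-acetoxy-3-methylpent-2-enoate
Product: 28 (2E,4S)-4-acetoxy-3-methylpent-2-enoic acid
Conditions: CF3CO2H, CH2Cl2, 0 °C to rt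
Reagents that add atoms: none
Why: Acidolysis of the tert-butyl ester (loss of 2-methylpropene) frees the acid while the acetate and the E-alkene stay untouched.

Step 21
Reactants: 24 1β,6α-diol; 28 (2E,4S)-4-acetoxy-3-methylpent-2-enoic acid (1.05 equiv)
Product: 29 C6 mono-ester: 24 with the 6α-oxygen acylated by (2E,4S)-4-acetoxy-3-methylpent-2-enoyl and the 1β-OH free
Conditions: DCC, DMAP (cat.), CH2Cl2, −10 to 0 °C
Reagents that add atoms: none
Why: Steglich esterification with one equivalent of acid should take the C6 allylic alcohol, which is flanked by a CH2 and a flat sp2 carbon, in preference to the C1 alcohol, which is wedged between C7a, the C2 isobutyrate, the C7 methylene and the syn C3 side chain; the configuration at C6 is retained.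

Step 22
Reactants: 29 C6 mono-ester
Product: 30 target CNP0131236.1, (1R,2R,3R,3aR,4S,6S,7aS)-3-[(1S)-1-acetoxyethyl]-6-{[(2E,4S)-4-acetoxy-3-methylpent-2-enoyl]oxy}-7-methylidene-4-[(2R)-2-methyloxiran-2-yl]octahydro-1H-indene-1,2-diyl bis(2-methylpropanoate)
Conditions: (i-PrCO)2O, Et3N, DMAP, CH2Cl2, rt to 35 °C
Reagents that add atoms: isobutyric anhydride, CC(C)C(=O)OC(=O)C(C)C
Why: Forcing DMAP-catalysed acylation of the remaining hindered C1 hydroxyl completes the target, and the base-stable oxirane, the exocyclic alkene and the other esters survive.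

Compound list
1 | ethyl (3S)-3-hydroxybutanoate | C[C@H](O)CC(=O)OCC | starting material
2 | ethyl (2S,3S)-2-[(benzyloxy)methyl]-3-hydroxybutanoate | CCOC(=O)[C@@H](COCc1ccccc1)[C@H](C)O | intermediate
3 | (2S,3S)-2-[(benzyloxy)methyl]butane-1,3-diol | OC[C@@H](COCc1ccccc1)[C@H](C)O | intermediate
4 | (4S,5R)-5-[(benzyloxy)methyl]-2,2,4-trimethyl-1,3-dioxane | CC1(C)OC[C@@H](COCc2ccccc2)[C@H](C)O1 | intermediate
5 | [(4S,5R)-2,2,4-trimethyl-1,3-dioxan-5-yl]methanol | CC1(C)OC[C@@H](CO)[C@H](C)O1 | intermediate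
6 | (4S,5R)-2,2,4-trimethyl-1,3-dioxane-5-carbaldehyde | CC1(C)OC[C@@H](C=O)[C@H](C)O1 | intermediate
7 | (1R,2R)-2-(methoxymethoxy)-1-[(4S,5S)-2,2,4-trimethyl-1,3-dioxan-5-yl]but-3-en-1-ol | C=C[C@@H](OCOC)[C@H](O)[C@@H]1COC(C)(C)O[C@H]1C | intermediate
8 | (1R,2R)-2-(methoxymethoxy)-1-[(4S,5R)-2,2,4-trimethyl-1,3-dioxan-5-yl]but-3-en-1-yl 2-methylpropanoate | C=C[C@@H](OCOC)[C@H](OC(=O)C(C)C)[C@@H]1COC(C)(C)O[C@H]1C | intermediate
9 | (3R,4R,5R,6S)-6-hydroxy-5-(hydroxymethyl)-3-(methoxymethoxy)hept-1-en-4-yl 2-methylpropanoate | C=C[C@@H](OCOC)[C@H](OC(=O)C(C)C)[C@H](CO)[C@H](C)O | intermediate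
10 | (3R,4R,5R,6S)-5-formyl-6-hydroxy-3-(methoxymethoxy)hept-1-en-4-yl 2-methylpropanoate (β-hydroxy aldehyde) | C=C[C@@H](OCOC)[C@H](OC(=O)C(C)C)[C@H](C=O)[C@H](C)O | intermediate (not isolated)
11 | (3E,5R,6R,7R)-5-[(1S)-1-hydroxyethyl]-7-(methoxymethoxy)-2-oxonona-3,8-dien-6-yl 2-methylpropanoate | C=C[C@@H](OCOC)[C@H](OC(=O)C(C)C)[C@H](/C=C/C(C)=O)[C@H](C)O | intermediate
12 | (3E,5R,6R,7R)-5-[(1S)-1-acetoxyethyl]-7-(methoxymethoxy)-2-oxonona-3,8-dien-6-yl 2-methylpropanoate | C=C[C@@H](OCOC)[C@H](OC(=O)C(C)C)[C@H](/C=C/C(C)=O)[C@H](C)OC(C)=O | intermediate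
13 | (3E,5R,6R,7R)-5-[(1S)-1-acetoxyethyl]-7-hydroxy-2-oxonona-3,8-dien-6-yl 2-methylpropanoate | C=C[C@@H](O)[C@H](OC(=O)C(C)C)[C@H](/C=C/C(C)=O)[C@H](C)OC(C)=O | intermediate
14 | 3-bromoprop-1-yne | C#CCBr | starting material
15 | dichloro(dimethyl)silane | C[Si](C)(Cl)Cl | starting material
16 | allenylmagnesium bromide | C=C=C[Mg]Br | intermediate (not isolated)
17 | chloro(dimethyl)(prop-2-yn-1-yl)silane | C#CC[Si](C)(C)Cl | intermediate
18 | (3E,5R,6R,7R)-5-[(1S)-1-acetoxyethyl]-7-{[dimethyl(prop-2-yn-1-yl)silyl]oxy}-2-oxonona-3,8-dien-6-yl 2-methylpropanoate | C=C[C@@H](O[Si](C)(C)CC#C)[C@H](OC(=O)C(C)C)[C@H](/C=C/C(C)=O)[C@H](C)OC(C)=O | intermediate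
19 | (1R,2R,3E)-2-[(1S)-1-acetoxyethyl]-1-[(6R)-4-ethenyl-2,2-dimethyl-3,6-dihydro-2H-1,2-oxasilin-6-yl]-5-oxohex-3-en-1-yl 2-methylpropanoate | C=CC1=C[C@H]([C@H](OC(=O)C(C)C)[C@H](/C=C/C(C)=O)[C@H](C)OC(C)=O)O[Si](C)(C)C1 | intermediate
20 | siloxane-bridged trans-hydrindene cycloadduct (C6=C7; 4β-acetyl; 3β-[(1S)-1-acetoxyethyl]; 2α-isobutyryloxy; 1β-O–SiMe2–CH2–C7; H-3a β; H-7a α) | C1C2=CC[C@H](C(C)=O)[C@@H]3[C@@H]2[C@@H](O[Si]1(C)C)[C@H](OC(=O)C(C)C)[C@H]3[C@H](C)OC(C)=O | intermediate
21 | lithium chlorohydrinate of 20 (4β-[(2R)-1-chloro-2-oxidopropan-2-yl]) | C1C2=CC[C@H]([C@]([O-])(C)CCl)[C@@H]3[C@@H]2[C@@H](O[Si]1(C)C)[C@H](OC(=O)C(C)C)[C@H]3[C@H](C)OC(C)=O.[Li+] | intermediate (not isolated)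
22 | siloxane-bridged hydrindene with 4β-[(2R)-2-methyloxiran-2-yl] | C1C2=CC[C@H]([C@]4(C)CO4)[C@@H]3[C@@H]2[C@@H](O[Si]1(C)C)[C@H](OC(=O)C(C)C)[C@H]3[C@H](C)OC(C)=O | intermediate
23 | 6α,7α-epoxide of 22 (epoxysilane) | C1[C@@]25O[C@H]5C[C@H]([C@]4(C)CO4)[C@@H]3[C@@H]2[C@@H](O[Si]1(C)C)[C@H](OC(=O)C(C)C)[C@H]3[C@H](C)OC(C)=O | intermediate (not isolated)
24 | 1β,6α-diol (7-methylidene; 2α-isobutyryloxy; 3β-[(1S)-1-acetoxyethyl]; 4β-[(2R)-2-methyloxiran-2-yl]; trans ring fusion) | C=C1[C@H]2[C@@H](O)[C@H](OC(=O)C(C)C)[C@@H]([C@H](C)OC(C)=O)[C@@H]2[C@@H]([C@]2(C)CO2)C[C@@H]1O | intermediate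
25 | (2S)-2-acetoxypropanoyl chloride | C[C@H](OC(C)=O)C(=O)Cl | starting material
26 | (2S)-3-oxobutan-2-yl acetate | C[C@H](OC(C)=O)C(C)=O | intermediate
27 | tert-butyl (2E,4S)-4-acetoxy-3-methylpent-2-enoate | C[C@H](OC(C)=O)/C(C)=C/C(=O)OC(C)(C)C | intermediate
28 | (2E,4S)-4-acetoxy-3-methylpent-2-enoic acid | C[C@H](OC(C)=O)/C(C)=C/C(=O)O | intermediate
29 | C6 mono-ester (1β-OH free) | C=C1[C@H]2[C@@H](O)[C@H](OC(=O)C(C)C)[C@@H]([C@H](C)OC(C)=O)[C@@H]2[C@@H]([C@]2(C)CO2)C[C@@H]1OC(=O)/C=C(\C)[C@H](C)OC(C)=O | intermediate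
30 | CNP0131236.1 | C=C1[C@H]2[C@@H](OC(=O)C(C)C)[C@H](OC(=O)C(C)C)[C@@H]([C@H](C)OC(C)=O)[C@@H]2[C@@H]([C@]2(C)CO2)C[C@@H]1OC(=O)/C=C(\C)[C@H](C)OC(C)=O | target

Total step count: 22. Longest linear sequence: 18 (steps 1–11, 13–17, 21, 22).

Steps most likely to fail

Step 15. Endo/exo control may erode, or the aluminium Lewis acid may strip silicon from the 2-(silylmethyl)diene (Sakurai-type desilylation after the first C–C bond) before the second bond forms. The fallback is an ionic Diels–Alder reaction with an allyl-cation dienophile, and it sets out from 19. Treatment with 1,2-bis(trimethylsilyloxy)ethane and catalytic Me3SiOTf in CH2Cl2 at −78 °C converts the enone in situ into its 2-alkenyl-1,3-dioxolan-2-ylium ion. This is a much stronger and more compact dienophile that should cyclise at −78 °C without a metal Lewis acid and collapse to the dioxolane-protected cycloadduct F1. PPTS in wet acetone then frees the ketone and the route is rejoined at 20.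

Step 14. The catalyst may be sequestered by the terminal alkyne. Alkyne-first initiation may lead to seven-membered endo-mode closure or to oligomers. The ruthenium alkylidene may also close onto the enone alkene. The fallback takes the enyne event away from the valuable substrate, and it sets out from 17 and 13. Cross enyne metathesis of 17 with ethylene (1 atm, second-generation Grubbs catalyst (H2IMes)(PCy3)Cl2Ru=CHPh) gives chloro(dimethyl)(2-methylidenebut-3-en-1-yl)silane F2. Imidazole-mediated silylation of 13 with it gives the dienylsilyl ether F3. A plain ene–ene ring-closing metathesis between the C7a vinyl group and the 1,1-disubstituted alkene then closes the six-membered ring, using the second-generation Hoveyda–Grubbs catalyst (H2IMes)Cl2Ru=CH(2-i-PrO-C6H4) at high dilution, and rejoins the route at 19.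

Step 21. Discrimination between the C6 and C1 hydroxyls may be insufficient, or the activated β,β-disubstituted enoic acid may deconjugate. The fallback separates the two alcohols by oxidation level, and it sets out from 24. MnO2 in CH2Cl2 oxidises only the allylic C6 alcohol to the 7-methylidene-6-ketone F4. Isobutyric anhydride/DMAP acylates the remaining C1 hydroxyl to give the bis-isobutyrate enone F5. Luche reduction (NaBH4, CeCl3·7H2O, MeOH, −78 °C) by axial hydride delivery gives the equatorial 6β-alcohol F6. A Mitsunobu esterification with 28 (PPh3, DIAD, toluene, 0 °C) then inverts C6 with the carboxylate as nucleophile, so no activated acyl species is needed, and it arrives directly at 30.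

Further compounds
F1 | step 15 | dioxolane-protected cycloadduct (20 with the acetyl C=O as its ethylene ketal) | C1C2=CC[C@H](C4(C)OCCO4)[C@@H]3[C@@H]2[C@@H](O[Si]1(C)C)[C@H](OC(=O)C(C)C)[C@H]3[C@H](C)OC(C)=O
F2 | step 14 | chloro(dimethyl)(2-methylidenebut-3-en-1-yl)silane | C=CC(=C)C[Si](C)(C)Cl
F3 | step 14 | (3E,5R,6R,7R)-5-[(1S)-1-acetoxyethyl]-7-{[dimethyl(2-methylidenebut-3-en-1-yl)silyl]oxy}-2-oxonona-3,8-dien-6-yl 2-methylpropanoate | C=C[C@@H](O[Si](C)(C)CC(=C)C=C)[C@H](OC(=O)C(C)C)[C@H](/C=C/C(C)=O)[C@H](C)OC(C)=O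
F4 | step 21 | 7-methylidene-6-ketone with free 1β-OH | C=C1[C@H]2[C@@H](O)[C@H](OC(=O)C(C)C)[C@@H]([C@H](C)OC(C)=O)[C@@H]2[C@@H]([C@]2(C)CO2)CC1=O
F5 | step 21 | 7-methylidene-6-ketone 1β,2α-bis(isobutyrate) | C=C1[C@H]2[C@@H](OC(=O)C(C)C)[C@H](OC(=O)C(C)C)[C@@H]([C@H](C)OC(C)=O)[C@@H]2[C@@H]([C@]2(C)CO2)CC1=O
F6 | step 21 | 6β-alcohol (C6 epimer) 1β,2α-bis(isobutyrate) | C=C1[C@H]2[C@@H](OC(=O)C(C)C)[C@H](OC(=O)C(C)C)[C@@H]([C@H](C)OC(C)=O)[C@@H]2[C@@H]([C@]2(C)CO2)C[C@H]1O
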